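The disconnection rests on the C3–C2 bond of the lactone ring (chroman-2-one numbering). C4, a diarylmethine carbon next to the C3 methylene, is the mark of an anti-Markovnikov hydrometalation of a 1,1-diarylethene, and C2 can wait on O1 as an activated carbonate. In one operation, CuH-catalysed enantioselective hydrocupration of an achiral diarylethene sets C4, and the primary alkylcopper so formed closes the dihydropyranone ring by attacking the tethered carbonate carbonyl. The precursor is a flat aryl pentafluorophenyl carbonate with an ortho 1-arylvinyl group and a ring-A bromine. The bromine later takes up the styryl arm by a Heck reaction, and three silyl ethers fall in the last step.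

Key step: step 5

Notation: ring A is the benzo ring of the chroman-2-one (O1, C2, C3, C4, C4a, C5 to C8, C8a); TIPS = tri(propan-2-yl)silyl, TIPSO = its oxy group.

Assumption: the facial sense of the hydrocupration for a given ligand enantiomer cannot be assigned in advance for this diarylethene; the enantiomer of DTBM-SEGPHOS to be taken is established on a first run.

Step 1
Reactants: 1 5-bromoresorcinol; 2 vanillic acid
Product: 3 (2-bromo-4,6-dihydroxyphenyl)(4-hydroxy-3-methoxyphenyl)methanone
Conditions: Eaton's reagent (P2O5 in MeSO3H) as solvent, 70 °C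
Reagents that add atoms: none
Why: Friedel–Crafts (Nencki-type) acylation, in which the activated acid 2 should attack 1 at the carbon ortho to one hydroxyl and para to the other (next to bromine) rather than at the more crowded carbon between the two hydroxyls, and the chelated ketone formed is deactivated against a second acylation.

Step 2
Reactants: 3 (2-bromo-4,6-dihydroxyphenyl)(4-hydroxy-3-methoxyphenyl)methanone
Product: 4 (2-bromo-6-hydroxy-4-TIPSO-phenyl)(3-methoxy-4-TIPSO-phenyl)methanone
Conditions: TIPSCl (2.1 equiv), imidazole, DMF, 0 °C to rt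
Reagents that add atoms: triisopropylsilyl chloride (TIPSCl), CC(C)[Si](Cl)(C(C)C)C(C)C
Why: Silylation of phenols, selective because the hydroxyl ortho to the carbonyl is hydrogen-bonded to it and hindered, so only the two other phenols should take up the bulky silyl group.

Step 3
Reactants: 4 (2-bromo-6-hydroxy-4-TIPSO-phenyl)(3-methoxy-4-TIPSO-phenyl)methanone
Product: 6 3-bromo-2-[1-(3-methoxy-4-TIPSO-phenyl)ethenyl]-5-TIPSO-phenol, via tertiary carbinol 5 (not isolated)
Conditions: MeMgBr (4 equiv), THF, 0 to 40 °C; aq NH4Cl; then TsOH·H2O (5 mol%), toluene, rt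
Reagents that add atoms: methylmagnesium bromide, C[Mg]Br
Why: Grignard addition to the non-enolisable diaryl ketone, held planar and activated as its magnesium phenoxide chelate, followed by acid-catalysed E1 dehydration of the doubly benzylic tertiary alcohol, which can only give the 1,1-diarylethene.

Step 4
Reactants: 6 3-bromo-2-[1-(3-methoxy-4-TIPSO-phenyl)ethenyl]-5-TIPSO-phenol
Product: 7 3-bromo-2-[1-(3-methoxy-4-TIPSO-phenyl)ethenyl]-5-TIPSO-phenyl pentafluorophenyl carbonate
Conditions: bis(pentafluorophenyl) carbonate (1.5 equiv), Et3N, DMAP (5 mol%), CH2Cl2, 0 °C to rt; short silica plug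
Reagents that add atoms: bis(pentafluorophenyl) carbonate, O=C(Oc1c(F)c(F)c(F)c(F)c1F)Oc1c(F)c(F)c(F)c(F)c1F
Why: DMAP-catalysed O-acylation (mixed carbonate formation) of the only free phenol; the excess reagent and the hindered phenol should prevent the symmetrical diaryl carbonate.

Step 5
Reactants: 7 3-bromo-2-[1-(3-methoxy-4-TIPSO-phenyl)ethenyl]-5-TIPSO-phenyl pentafluorophenyl carbonate
Product: 8 (4R)-5-bromo-4-(3-methoxy-4-TIPSO-phenyl)-7-TIPSO-chroman-2-one
Conditions: Cu(OAc)2 (5 mol%), DTBM-SEGPHOS (5.5 mol%, the enantiomer that gives the (4R)-lactone), (MeO)2MeSiH (2 equiv), THF, 40 °C, no proton source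
Reagents that add atoms: none
Why: Proposed new method: the ligated CuH formed from Cu(OAc)2, the bisphosphine and the silane should add across the 1,1-diarylethene with copper on the terminal CH2 and hydride on the diaryl carbon, and the primary alkylcopper should then attack the tethered carbonate carbonyl, forming the C3–C2 bond and expelling pentafluorophenoxide, whose copper salt the silane turns back into CuH; the closest known reaction types are CuH-catalysed enantioselective hydroacylation and hydrocarboxylation of alkenes with anhydrides and fluoroformates, anti-Markovnikov hydrocupration of 1,1-disubstituted alkenes, and intramolecular acylation of alkylcopper species by carbamoyl chlorides. The lactone ring closes by a 6-exo-trig acyl substitution, C3 attacking the exocyclic C=O of the carbonate through a six-membered transition state. The new stereocenter C4 is set in the hydride-transfer step by the chiral bisphosphine, which must tell the coplanar, conjugated guaiacyl ring from the perpendicular 2,6-disubstituted ring A; C4 is β to copper and not acidic, so it should not scramble afterwards. The step needs copper on the terminal carbon (secured by 1,1-disubstitution, the tertiary diarylmethylcopper being too crowded), C–C closure instead of protodemetalation (no proton source), collapse of the tetrahedral intermediate with the ring intact (pentafluorophenoxide is a far better leaving group than the ring-A phenoxide), and survival of C–Br and the silyl ethers (inert to CuH).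

Step 6
Reactants: 9 2-methoxy-4-vinylphenol
Product: 10 (4-ethenyl-2-methoxyphenoxy)tri(propan-2-yl)silane
Conditions: TIPSCl (1.1 equiv), imidazole, CH2Cl2, rt
Reagents that add atoms: triisopropylsilyl chloride (TIPSCl), CC(C)[Si](Cl)(C(C)C)C(C)C
Why: Silylation of the phenol, which masks the acidic hydroxyl and keeps the electron-rich styrene from polymerising in the coupling.

Step 7
Reactants: 8 (4R)-5-bromo-4-(3-methoxy-4-TIPSO-phenyl)-7-TIPSO-chroman-2-one; 10 (4-ethenyl-2-methoxyphenoxy)tri(propan-2-yl)silane
Product: 11 (4R)-4-(3-methoxy-4-TIPSO-phenyl)-5-[(E)-2-(3-methoxy-4-TIPSO-phenyl)ethenyl]-7-TIPSO-chroman-2-one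
Conditions: Pd(P(t-Bu)3)2 (5 mol%), Cy2NMe (1.5 equiv), 1,4-dioxane, 80 °C
Reagents that add atoms: none
Why: Mizoroki–Heck reaction, in which oxidative addition of the ortho-substituted aryl bromide to zerovalent palladium, syn-carbopalladation at the terminal carbon of the styrene and syn-β-hydride elimination should give the (E)-stilbene, while the hindered amine base is too weak to open the lactone or touch C4–H.

Step 8
Reactants: 11 (4R)-4-(3-methoxy-4-TIPSO-phenyl)-5-[(E)-2-(3-methoxy-4-TIPSO-phenyl)ethenyl]-7-TIPSO-chroman-2-one
Product: 12 (4R)-7-hydroxy-4-(4-hydroxy-3-methoxyphenyl)-5-[(E)-2-(4-hydroxy-3-methoxyphenyl)ethenyl]chroman-2-one (CNP0277187.1)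
Conditions: TBAF (3.6 equiv), AcOH (4 equiv), THF, 0 °C to rt
Reagents that add atoms: none
Why: Fluoride-mediated cleavage of the three aryl silyl ethers, with acetic acid buffering the phenoxides so that the aryl lactone should stay closed and C4 untouched.

Compound list
1 | 5-bromoresorcinol (5-bromobenzene-1,3-diol) | Oc1cc(O)cc(Br)c1 | starting material
2 | vanillic acid (4-hydroxy-3-methoxybenzoic acid) | COc1cc(C(=O)O)ccc1O | starting material
3 | (2-bromo-4,6-dihydroxyphenyl)(4-hydroxy-3-methoxyphenyl)methanone | COc1cc(C(=O)c2c(O)cc(O)cc2Br)ccc1O | intermediate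
4 | (2-bromo-6-hydroxy-4-TIPSO-phenyl)(3-methoxy-4-TIPSO-phenyl)methanone | COc1cc(C(=O)c2c(O)cc(O[Si](C(C)C)(C(C)C)C(C)C)cc2Br)ccc1O[Si](C(C)C)(C(C)C)C(C)C | intermediate
5 | 3-bromo-2-[1-hydroxy-1-(3-methoxy-4-TIPSO-phenyl)ethyl]-5-TIPSO-phenol, racemic tertiary carbinol | COc1cc(C(C)(O)c2c(O)cc(O[Si](C(C)C)(C(C)C)C(C)C)cc2Br)ccc1O[Si](C(C)C)(C(C)C)C(C)C | intermediate
6 | 3-bromo-2-[1-(3-methoxy-4-TIPSO-phenyl)ethenyl]-5-TIPSO-phenol | C=C(c1ccc(O[Si](C(C)C)(C(C)C)C(C)C)c(OC)c1)c1c(O)cc(O[Si](C(C)C)(C(C)C)C(C)C)cc1Br | intermediate
7 | 3-bromo-2-[1-(3-methoxy-4-TIPSO-phenyl)ethenyl]-5-TIPSO-phenyl pentafluorophenyl carbonate | C=C(c1ccc(O[Si](C(C)C)(C(C)C)C(C)C)c(OC)c1)c1c(Br)cc(O[Si](C(C)C)(C(C)C)C(C)C)cc1OC(=O)Oc1c(F)c(F)c(F)c(F)c1F | intermediate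
8 | (4R)-5-bromo-4-(3-methoxy-4-TIPSO-phenyl)-7-TIPSO-chroman-2-one | Brc1cc(O[Si](C(C)C)(C(C)C)C(C)C)cc2c1[C@@H](c1ccc(O[Si](C(C)C)(C(C)C)C(C)C)c(OC)c1)CC(=O)O2 | intermediate
9 | 2-methoxy-4-vinylphenol | C=Cc1ccc(O)c(OC)c1 | starting material
10 | (4-ethenyl-2-methoxyphenoxy)tri(propan-2-yl)silane | C=Cc1ccc(O[Si](C(C)C)(C(C)C)C(C)C)c(OC)c1 | intermediate
11 | (4R)-4-(3-methoxy-4-TIPSO-phenyl)-5-[(E)-2-(3-methoxy-4-TIPSO-phenyl)ethenyl]-7-TIPSO-chroman-2-one | COc1cc(/C=C/c2cc(O[Si](C(C)C)(C(C)C)C(C)C)cc3c2[C@@H](c2ccc(O[Si](C(C)C)(C(C)C)C(C)C)c(OC)c2)CC(=O)O3)ccc1O[Si](C(C)C)(C(C)C)C(C)C | intermediate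
12 | (4R)-7-hydroxy-4-(4-hydroxy-3-methoxyphenyl)-5-[(E)-2-(4-hydroxy-3-methoxyphenyl)ethenyl]chroman-2-one | COc1cc(/C=C/c2cc(O)cc3c2[C@@H](c2ccc(O)c(OC)c2)CC(=O)O3)ccc1O | target

Total step count: 8. Longest linear sequence: 7 steps (steps 1, 2, 3, 4, 5, 7, 8).

Steps most likely to fail

Step 5 (Proposed new method). Hydrocupration of the crowded diarylethene, whose two faces are flanked by the ortho bromine and the ortho carbonate of the perpendicular ring A, may be slower than hydride attack of CuH on the activated carbonate (loss of the tether) or on the lactone product (over-reduction to the lactol). Facial discrimination between the two aryl groups may also be poor. The fallback uses known chemistry and sets out from phenol 6, so step 4 is skipped: palladium-catalysed enantioselective intramolecular hydroesterification of the 2-(1-arylvinyl)phenol under carbon monoxide (Pd(OAc)2, a chiral bisphosphine such as (R)-DTBM-SEGPHOS, TsOH as co-catalyst, CO 5 bar, toluene, 60 °C). A palladium hydride should add anti-Markovnikov to the diarylethene and set C4, CO insertion forms the C3–C2 bond, and the phenol closes the lactone. The fallback comes back to the route at 8.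

Step 1. C-aroylation may be sluggish, because the 4-hydroxyaroyl cation is a weak electrophile and the ring of 1 is deactivated by bromine, so that O-acylation and attack at the carbon between the two hydroxyls compete. The fallback sets out from 1 and moves the aryl–carbon bond formation to a Grignard addition. Acetylation with AcOH and BF3·OEt2 at 90 °C, a small electrophile whose product is held as its BF2 chelate, should give 1-(2-bromo-4,6-dihydroxyphenyl)ethan-1-one F1. Selective silylation of the non-chelated hydroxyl (TIPSCl 1.05 equiv, imidazole, DMF, 0 °C) should give 1-(2-bromo-6-hydroxy-4-TIPSO-phenyl)ethan-1-one F2. Separately, commercial 4-bromo-2-methoxyphenol is silylated (TIPSCl, imidazole, CH2Cl2) to (4-bromo-2-methoxyphenoxy)tri(propan-2-yl)silane F3 and converted with Mg in THF into (3-methoxy-4-TIPSO-phenyl)magnesium bromide F4. Ketone F2, deprotonated at the phenol with MeMgBr (1 equiv), should take up F4 (LaCl3·2LiCl, THF, 0 °C to rt) to give carbinol 5, where the fallback comes back to the route; dehydration follows as in step 3.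

Step 3. 1,2-Addition to the carbonyl flanked by bromine and the magnesium phenoxide may be slow, so that ketone is returned or the silyl ether para to the carbonyl is attacked on forcing. The fallback sets out from 4 and replaces addition–elimination by a titanium–methylene carbonyl olefination: Takai–Lombardo methylenation (Zn, CH2Br2, TiCl4, THF/CH2Cl2, 0 °C to rt, excess reagent to cover the free phenol). This is non-basic and little sensitive to steric crowding, and should give the diarylethene directly, coming back to the route at 6.

Further compounds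
F0 | step 5 | none | none
F1 | step 1 | 1-(2-bromo-4,6-dihydroxyphenyl)ethan-1-one | CC(=O)c1c(O)cc(O)cc1Br
F2 | step 1 | 1-(2-bromo-6-hydroxy-4-TIPSO-phenyl)ethan-1-one | CC(=O)c1c(O)cc(O[Si](C(C)C)(C(C)C)C(C)C)cc1Br
F3 | step 1 | (4-bromo-2-methoxyphenoxy)tri(propan-2-yl)silane | COc1cc(Br)ccc1O[Si](C(C)C)(C(C)C)C(C)C
F4 | step 1 | (3-methoxy-4-TIPSO-phenyl)magnesium bromide | COc1cc([Mg]Br)ccc1O[Si](C(C)C)(C(C)C)C(C)C
F0 | step 3 | none | none
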